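**Plan**

- Retrosynthesis: the three O-protecting groups come off last. Ring C is cut at C3–C4 and at C2=C3, so C3 and its oxygen leave as an alkoxymethylene ylide and a ring A aroyl fluoride remains, with the ring B acid attached as an aryl ester to the ortho oxygen (the future O1–C2 bond). That ester C–O bond, the two aryl–prenyl bonds and the pyran of the chromene are cut next.
- Enabling feature: C3 is a single oxygen-bearing carbon between the C4 carbonyl (bonded to C4a of ring A) and C2 (bonded to ring B and O1). One carbon nucleophile that is first acylated and then olefinates can therefore make both of its ring bonds.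
- Forward: ring A is prepared as a 3,5-diprenylated, bis-MOM 2,4,6-trihydroxybenzoate. Ring B with its fused dimethylpyran is made from resorcinol and converted into the 7-carboxylic acid. The two are joined as an aryl ester, the ring A carboxyl is freed and turned into the acyl fluoride, ring C is closed, and the hydroxyls are released.
- Order of ring formation: the pyran of the chromene first, ring C second; rings A and B come from the aromatic starting materials.
- Stereochemistry: the target has no stereocentre and no alkene with geometric isomers, so nothing has to be set.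

Key step: step 10

Remark: "prenyl" means 3-methylbut-2-en-1-yl and MOM means methoxymethyl throughout; all compounds of the main route are achiral, so their SMILES carry no stereodescriptors.

**Route**

Step 1
Reactants: 1 2,4,6-trihydroxybenzoic acid
Product: 2 allyl 2,4,6-trihydroxybenzoate
Conditions: allyl bromide (1.1 equiv), KHCO3 (1.2 equiv), DMF, rt
Reagents that add atoms: allyl bromide, C=CCBr
Why: Carboxylate O-alkylation (SN2) under KHCO3 ionises only the carboxylic acid, so the allyl ester should form without O-allylation of the phenols and without the heating that would decarboxylate the acid.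

Step 2
Reactants: 2 allyl 2,4,6-trihydroxybenzoate; 3 prenyl bromide
Product: 4 allyl 2,4,6-trihydroxy-3,5-diprenylbenzoate
Conditions: 3 (2.1 equiv in total, added in portions), DBU (2.2 equiv), THF, 0 °C → rt
Reagents that add atoms: prenyl bromide, CC(C)=CCBr (the second equivalent; the first is reactant 3)
Why: Base-mediated C-alkylation of the phloroglucinol ring (the phenoxide acts as a vinylogous enolate, a Friedel–Crafts-type allylation long used for acylphloroglucinols) consumes two molecules of prenyl bromide per molecule of 2 and should place one prenyl group on each of the two equivalent free ring carbons C3 and C5, with portionwise addition at low temperature holding back O-prenylation and geminal over-alkylation.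

Step 3
Reactants: 4 allyl 2,4,6-trihydroxy-3,5-diprenylbenzoate
Product: 5 allyl 2-hydroxy-4,6-bis(methoxymethoxy)-3,5-diprenylbenzoate
Conditions: MOMCl (2.2 equiv), i-Pr2NEt (3 equiv), CH2Cl2, 0 °C → rt
Reagents that add atoms: chloromethyl methyl ether, COCCl
Why: Williamson-type acetal formation should take the 4-hydroxyl and one of the two equivalent ortho hydroxyls, while the last ortho hydroxyl stays free because it is hydrogen-bonded to the ester carbonyl, the usual outcome for 2,4,6-trihydroxyaryl carbonyl compounds.

Step 4
Reactants: 6 resorcinol; 7 3-methylbut-2-enal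
Product: 8 2,2-dimethyl-2H-chromen-7-ol
Conditions: 6 (2 equiv), 7 (1 equiv), ethylenediammonium diacetate (10 mol %), xylene, reflux
Reagents that add atoms: none
Why: Amine-salt-catalysed Knoevenagel-type condensation of the phenol with the enal gives an ortho-quinone methide that closes by oxa-6π electrocyclisation (formal [3+3] chromene annulation), and attack through the less hindered C4 of resorcinol places the remaining hydroxyl at C7 while the excess of resorcinol limits a second annulation.

Step 5
Reactants: 8 2,2-dimethyl-2H-chromen-7-ol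
Product: 9 2,2-dimethyl-2H-chromen-7-yl trifluoromethanesulfonate
Conditions: Tf2O (1.1 equiv), pyridine, CH2Cl2, 0 °C
Reagents that add atoms: trifluoromethanesulfonic anhydride, O=S(=O)(OS(=O)(=O)C(F)(F)F)C(F)(F)F
Why: O-Sulfonylation of the phenol gives the aryl triflate that the palladium-catalysed carbonylation needs, and the chromene alkene is inert to the buffered conditions.

Step 6
Reactants: 9 2,2-dimethyl-2H-chromen-7-yl trifluoromethanesulfonate
Product: 10 2,2-dimethyl-2H-chromene-7-carboxylic acid
Conditions: Pd(OAc)2 (5 mol %), 1,1'-bis(diphenylphosphino)ferrocene (10 mol %), KOAc (4 equiv), CO (1 atm), DMSO, 60 °C; aq. HCl work-up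
Reagents that add atoms: carbon monoxide, [C-]#[O+]; potassium acetate, CC(=O)[O-].[K+] (supplies the second carboxyl oxygen through the mixed anhydride)
Why: Palladium-catalysed hydroxycarbonylation of an aryl triflate (oxidative addition, CO insertion, capture of the acylpalladium by acetate and collapse of the mixed anhydride to the carboxylate) should give the acid directly, with the chromene alkene taking no part.

Step 7
Reactants: 10 2,2-dimethyl-2H-chromene-7-carboxylic acid; 5 allyl 2-hydroxy-4,6-bis(methoxymethoxy)-3,5-diprenylbenzoate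
Product: 12 allyl 2-[(2,2-dimethyl-2H-chromene-7-carbonyl)oxy]-4,6-bis(methoxymethoxy)-3,5-diprenylbenzoate, via acid chloride 11 (not isolated)
Conditions: 10, 1-chloro-N,N,2-trimethylprop-1-en-1-amine (1.1 equiv), CH2Cl2, 0 °C → rt; then 5, Et3N (2 equiv), DMAP (0.2 equiv), CH2Cl2, 0 °C → rt
Reagents that add atoms: none
Why: The α-chloroenamine converts the acid into its chloride under neutral conditions that spare the acid-sensitive chromene, and DMAP-catalysed acylation should then esterify the only free phenol of 5 despite its hydrogen bond and its two flanking substituents.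

Step 8
Reactants: 12 allyl 2-[(2,2-dimethyl-2H-chromene-7-carbonyl)oxy]-4,6-bis(methoxymethoxy)-3,5-diprenylbenzoate
Product: 13 2-[(2,2-dimethyl-2H-chromene-7-carbonyl)oxy]-4,6-bis(methoxymethoxy)-3,5-diprenylbenzoic acid
Conditions: Pd(PPh3)4 (5 mol %), N-methylaniline (2 equiv), THF, rt; cold dilute citric acid wash, used without delay
Reagents that add atoms: none
Why: In this Tsuji–Trost deallylation zerovalent palladium ionises only the allyl ester and the π-allyl complex is trapped by N-methylaniline, which is too weak a nucleophile to aminolyse the aryl ester, while the C-prenyl groups (not allylic esters), the chromene and the MOM acetals are left alone.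

Step 9
Reactants: 13 2-[(2,2-dimethyl-2H-chromene-7-carbonyl)oxy]-4,6-bis(methoxymethoxy)-3,5-diprenylbenzoic acid
Product: 14 2-[(2,2-dimethyl-2H-chromene-7-carbonyl)oxy]-4,6-bis(methoxymethoxy)-3,5-diprenylbenzoyl fluoride
Conditions: cyanuric fluoride (1.0 equiv), pyridine (1 equiv), CH2Cl2, −10 °C → rt
Reagents that add atoms: cyanuric fluoride (2,4,6-trifluoro-1,3,5-triazine), Fc1nc(F)nc(F)n1
Why: Deoxyfluorination of the carboxylic acid (carboxylate substitution on the triazine, then return of fluoride to the acyl carbon) should give an isolable acyl fluoride without any HCl, so the ortho MOM acetal is not cleaved and cannot cyclise onto the acyl carbon.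

Step 10
Reactants: 14 2-[(2,2-dimethyl-2H-chromene-7-carbonyl)oxy]-4,6-bis(methoxymethoxy)-3,5-diprenylbenzoyl fluoride; 15 [2-(trimethylsilyl)ethoxymethyl]triphenylphosphonium chloride
Product: 18 2-(2,2-dimethyl-2H-chromen-7-yl)-5,7-bis(methoxymethoxy)-6,8-diprenyl-3-[2-(trimethylsilyl)ethoxy]-4H-chromen-4-one, via alkoxymethylene phosphorane 16 (not isolated), via keto phosphorane 17 (not isolated)
Conditions: 15 (2.1 equiv), LiN(SiMe3)2 (2.1 equiv), THF, −78 → 0 °C; this solution added slowly to 14 in THF at −78 °C, then rt; then toluene, 90 °C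
Reagents that add atoms: none
Why: Proposed new method: the non-stabilised α-alkoxy ylide 16 adds through carbon to the acyl fluoride of 14 at −78 °C, fluoride leaves (removed as insoluble LiF) and a second equivalent of 16 takes the acidic proton to give the α-alkoxy-β-keto phosphorane 17 (C3–C4 bond), whose ylide carbon on heating attacks the neighbouring aryl ester carbonyl and forms an oxaphosphetane that collapses with loss of Ph3P=O to the C2=C3 bond. The closest known reaction type is the chromone and flavone synthesis in which a simple ylide is acylated by an activated O-acylsalicylic acid derivative and the resulting keto-ylide undergoes intramolecular Wittig olefination of the aryl ester; this has been shown only for ylides without an α-oxygen, so the tetrasubstituted, oxygen-bearing C2=C3 bond is new, and the α-alkoxy group, which makes the keto-ylide more nucleophilic, should offset the added crowding. Ring C closes in a 6-exo-trig mode, because the ester C=O attacked by the ylide carbon lies outside the forming six-membered ring and the ortho arrangement holds the two partners together. No stereocentre is created and the ring alkene has no geometric isomer. The step needs acylation at the acyl fluoride and not at the aryl ester, which should be secured by the far higher electrophilicity and small leaving group of the acyl fluoride at −78 °C, by adding the ylide to 14 so that free ylide never accumulates, and by the ester olefination setting in only on heating. Only base is present, so the prenyl groups, the chromene and the MOM acetals should survive.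

Step 11
Reactants: 18 2-(2,2-dimethyl-2H-chromen-7-yl)-5,7-bis(methoxymethoxy)-6,8-diprenyl-3-[2-(trimethylsilyl)ethoxy]-4H-chromen-4-one
Product: 19 2-(2,2-dimethyl-2H-chromen-7-yl)-3-hydroxy-5,7-bis(methoxymethoxy)-6,8-diprenyl-4H-chromen-4-one
Conditions: Bu4NF (3 equiv), THF, rt → 50 °C, argon; aq. NH4Cl
Reagents that add atoms: none
Why: Fluoride attacks silicon and the 2-(trimethylsilyl)ethyl ether fragments by β-elimination to ethylene, Me3SiF and the 3-oxido flavone (a leaving group comparable to a phenoxide), while MOM acetals, prenyl groups and the chromene are inert to fluoride.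

Step 12
Reactants: 19 2-(2,2-dimethyl-2H-chromen-7-yl)-3-hydroxy-5,7-bis(methoxymethoxy)-6,8-diprenyl-4H-chromen-4-one
Product: 20 target
Conditions: HCl (3 M aq., 10 equiv), MeOH, 40 °C
Reagents that add atoms: none
Why: Acid-catalysed acetal exchange with methanol should remove both MOM groups (the 5-O-MOM group especially easily, since the freed hydroxyl hydrogen-bonds to the C4 carbonyl) under dilute, warm conditions of the kind routinely tolerated by ortho-prenyl phenols and 2,2-dimethylchromenes.

**Compound list**

1 | 2,4,6-trihydroxybenzoic acid | O=C(O)c1c(O)cc(O)cc1O | starting material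
2 | allyl 2,4,6-trihydroxybenzoate | C=CCOC(=O)c1c(O)cc(O)cc1O | intermediate
3 | prenyl bromide (1-bromo-3-methylbut-2-ene) | CC(C)=CCBr | starting material
4 | allyl 2,4,6-trihydroxy-3,5-diprenylbenzoate | C=CCOC(=O)c1c(O)c(CC=C(C)C)c(O)c(CC=C(C)C)c1O | intermediate
5 | allyl 2-hydroxy-4,6-bis(methoxymethoxy)-3,5-diprenylbenzoate | C=CCOC(=O)c1c(O)c(CC=C(C)C)c(OCOC)c(CC=C(C)C)c1OCOC | intermediate
6 | resorcinol | Oc1cccc(O)c1 | starting material
7 | 3-methylbut-2-enal | CC(C)=CC=O | starting material
8 | 2,2-dimethyl-2H-chromen-7-ol | CC1(C)C=Cc2ccc(O)cc2O1 | intermediate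
9 | 2,2-dimethyl-2H-chromen-7-yl trifluoromethanesulfonate | CC1(C)C=Cc2ccc(OS(=O)(=O)C(F)(F)F)cc2O1 | intermediate
10 | 2,2-dimethyl-2H-chromene-7-carboxylic acid | CC1(C)C=Cc2ccc(C(=O)O)cc2O1 | intermediate
11 | 2,2-dimethyl-2H-chromene-7-carbonyl chloride | CC1(C)C=Cc2ccc(C(=O)Cl)cc2O1 | intermediate
12 | allyl 2-[(2,2-dimethyl-2H-chromene-7-carbonyl)oxy]-4,6-bis(methoxymethoxy)-3,5-diprenylbenzoate | C=CCOC(=O)c1c(OC(=O)c2ccc3c(c2)OC(C)(C)C=C3)c(CC=C(C)C)c(OCOC)c(CC=C(C)C)c1OCOC | intermediate
13 | 2-[(2,2-dimethyl-2H-chromene-7-carbonyl)oxy]-4,6-bis(methoxymethoxy)-3,5-diprenylbenzoic acid | O=C(O)c1c(OC(=O)c2ccc3c(c2)OC(C)(C)C=C3)c(CC=C(C)C)c(OCOC)c(CC=C(C)C)c1OCOC | intermediate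
14 | 2-[(2,2-dimethyl-2H-chromene-7-carbonyl)oxy]-4,6-bis(methoxymethoxy)-3,5-diprenylbenzoyl fluoride | O=C(F)c1c(OC(=O)c2ccc3c(c2)OC(C)(C)C=C3)c(CC=C(C)C)c(OCOC)c(CC=C(C)C)c1OCOC | intermediate
15 | [2-(trimethylsilyl)ethoxymethyl]triphenylphosphonium chloride | C[Si](C)(C)CCOC[P+](c1ccccc1)(c1ccccc1)c1ccccc1.[Cl-] | starting material
16 | [2-(trimethylsilyl)ethoxy]methylenetriphenylphosphorane | C[Si](C)(C)CCOC=P(c1ccccc1)(c1ccccc1)c1ccccc1 | intermediate
17 | 1-{2-[(2,2-dimethyl-2H-chromene-7-carbonyl)oxy]-4,6-bis(methoxymethoxy)-3,5-diprenylphenyl}-2-[2-(trimethylsilyl)ethoxy]-2-(triphenylphosphoranylidene)ethan-1-one | C[Si](C)(C)CCOC(=P(c1ccccc1)(c1ccccc1)c1ccccc1)C(=O)c1c(OC(=O)c2ccc3c(c2)OC(C)(C)C=C3)c(CC=C(C)C)c(OCOC)c(CC=C(C)C)c1OCOC | intermediate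
18 | 2-(2,2-dimethyl-2H-chromen-7-yl)-5,7-bis(methoxymethoxy)-6,8-diprenyl-3-[2-(trimethylsilyl)ethoxy]-4H-chromen-4-one | C[Si](C)(C)CCOc1c(-c2ccc3c(c2)OC(C)(C)C=C3)oc2c(CC=C(C)C)c(OCOC)c(CC=C(C)C)c(OCOC)c2c1=O | intermediate
19 | 2-(2,2-dimethyl-2H-chromen-7-yl)-3-hydroxy-5,7-bis(methoxymethoxy)-6,8-diprenyl-4H-chromen-4-one | Oc1c(-c2ccc3c(c2)OC(C)(C)C=C3)oc2c(CC=C(C)C)c(OCOC)c(CC=C(C)C)c(OCOC)c2c1=O | intermediate
20 | 2-(2,2-dimethyl-2H-chromen-7-yl)-3,5,7-trihydroxy-6,8-diprenyl-4H-chromen-4-one | CC(C)=CCc1c(O)c(CC=C(C)C)c2oc(-c3ccc4c(c3)OC(C)(C)C=C4)c(O)c(=O)c2c1O | target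

**Step count**

Total steps: 12. Longest linear sequence: 9 steps (steps 1–3 and 7–12 from 1; the ring B branch, steps 4–6 and 7–12 from 6, is equally long).

**Steps most likely to fail**

Step 10 (bears the new-method label). The ylide may attack the unhindered aroyl ester carbonyl instead of the di-ortho-substituted acyl fluoride, which would transfer or lose the ring B acyl group. The crowded α-alkoxy keto-ylide may also fail to olefinate the ester on heating, or may shift the aroyl group to its enolate oxygen. The fallback introduces the C3 oxygen after ring closure and uses only known chemistry; it sets out from acyl fluoride 14 and comes back to the route at 19, before step 12. Treating 14 with methylenetriphenylphosphorane (2 equiv, from Ph3PCH3Br and LiN(SiMe3)2, THF, −78 °C → rt) would give {2-[(2,2-dimethyl-2H-chromene-7-carbonyl)oxy]-4,6-bis(methoxymethoxy)-3,5-diprenylbenzoyl}methylenetriphenylphosphorane F1. Heating F1 in toluene would close it, by the established intramolecular ester Wittig reaction, to the 3-unsubstituted flavone 2-(2,2-dimethyl-2H-chromen-7-yl)-5,7-bis(methoxymethoxy)-6,8-diprenyl-4H-chromen-4-one F2. C3 lithiation of F2 with LiN(i-Pr)2 (THF, −78 °C) and trapping with B(OMe)3 would give dimethyl [2-(2,2-dimethyl-2H-chromen-7-yl)-5,7-bis(methoxymethoxy)-6,8-diprenyl-4-oxo-4H-chromen-3-yl]boronate F3. Oxidation of F3 with NaBO3·4H2O in THF/H2O, a nucleophilic oxidant that does not epoxidise the prenyl or chromene alkenes, would give 19.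

Step 2. O-Prenylation and geminal over-alkylation to dearomatised products may compete with the wanted double C-alkylation, so the 3,5-diprenyl compound may form in low amount and be hard to separate. The fallback replaces electrophilic alkylation of the phenoxide by directed ortho-metalation; it sets out from prenyl bromide 3, with commercial phloroglucinol as the arene partner, and comes back to the route at 5, before step 7. Phloroglucinol would be converted with MOMCl and i-Pr2NEt into 1,3,5-tris(methoxymethoxy)benzene F4. Lithiation between two acetal oxygens (n-BuLi, THF, 0 °C), transmetalation with CuBr·SMe2 and alkylation with 3 would give 1,3,5-tris(methoxymethoxy)-2-prenylbenzene F5, and repeating the sequence would give 1,3,5-tris(methoxymethoxy)-2,4-diprenylbenzene F6. A third lithiation at the last ring position and a quench with allyl chloroformate at −78 °C would give allyl 2,4,6-tris(methoxymethoxy)-3,5-diprenylbenzoate F7. Chelation-controlled cleavage of one ortho MOM group with MgBr2·OEt2 (Et2O/toluene, rt), in which the ester carbonyl and the ortho acetal oxygen bind magnesium together, would give 5.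

Step 4. The annulation may run at C2 of resorcinol (giving the 5-hydroxy isomer) or twice on the same ring, and the enal may oligomerise at the temperature needed. The fallback builds the pyran at the ketone oxidation level; it sets out from resorcinol 6 and comes back to the route at triflate 9, before step 6. Friedel–Crafts acylation and oxa-Michael closure of 6 with 3-methylbut-2-enoic acid in P2O5/MeSO3H at 70 °C would give 7-hydroxy-2,2-dimethylchroman-4-one F8. Triflation (Tf2O, pyridine) would give 2,2-dimethyl-4-oxochroman-7-yl trifluoromethanesulfonate F9, and reduction with NaBH4 in MeOH would give racemic 4-hydroxy-2,2-dimethylchroman-7-yl trifluoromethanesulfonate F10. Acid-catalysed dehydration of F10 (p-TsOH, toluene, 80 °C) would give 9.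

**Further compounds**

F1 | step 10 | {2-[(2,2-dimethyl-2H-chromene-7-carbonyl)oxy]-4,6-bis(methoxymethoxy)-3,5-diprenylbenzoyl}methylenetriphenylphosphorane | O=C(C=P(c1ccccc1)(c1ccccc1)c1ccccc1)c1c(OC(=O)c2ccc3c(c2)OC(C)(C)C=C3)c(CC=C(C)C)c(OCOC)c(CC=C(C)C)c1OCOC
F2 | step 10 | 2-(2,2-dimethyl-2H-chromen-7-yl)-5,7-bis(methoxymethoxy)-6,8-diprenyl-4H-chromen-4-one | O=c1cc(-c2ccc3c(c2)OC(C)(C)C=C3)oc2c(CC=C(C)C)c(OCOC)c(CC=C(C)C)c(OCOC)c12
F3 | step 10 | dimethyl [2-(2,2-dimethyl-2H-chromen-7-yl)-5,7-bis(methoxymethoxy)-6,8-diprenyl-4-oxo-4H-chromen-3-yl]boronate | COB(OC)c1c(-c2ccc3c(c2)OC(C)(C)C=C3)oc2c(CC=C(C)C)c(OCOC)c(CC=C(C)C)c(OCOC)c2c1=O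
F4 | step 2 | 1,3,5-tris(methoxymethoxy)benzene | COCOc1cc(OCOC)cc(OCOC)c1
F5 | step 2 | 1,3,5-tris(methoxymethoxy)-2-prenylbenzene | COCOc1cc(OCOC)c(CC=C(C)C)c(OCOC)c1
F6 | step 2 | 1,3,5-tris(methoxymethoxy)-2,4-diprenylbenzene | COCOc1cc(OCOC)c(CC=C(C)C)c(OCOC)c1CC=C(C)C
F7 | step 2 | allyl 2,4,6-tris(methoxymethoxy)-3,5-diprenylbenzoate | C=CCOC(=O)c1c(OCOC)c(CC=C(C)C)c(OCOC)c(CC=C(C)C)c1OCOC
F8 | step 4 | 7-hydroxy-2,2-dimethylchroman-4-one | CC1(C)CC(=O)c2ccc(O)cc2O1
F9 | step 4 | 2,2-dimethyl-4-oxochroman-7-yl trifluoromethanesulfonate | CC1(C)CC(=O)c2ccc(OS(=O)(=O)C(F)(F)F)cc2O1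
F10 | step 4 | racemic 4-hydroxy-2,2-dimethylchroman-7-yl trifluoromethanesulfonate | CC1(C)CC(O)c2ccc(OS(=O)(=O)C(F)(F)F)cc2O1
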